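## The problem

The target 18 is a 24-membered macrocycle in which two (E)-cinnamoyl units acylate N1 and N8 of spermidine and are tied together by a diaryl ether. Locants used throughout: ring A carries its propenoyl chain at C1, the ether oxygen at C3 and the sulfated oxygen at C4; ring B carries its chain at C1' and the ether oxygen at C4'.

There are no stereocentres. The only stereochemical elements are the two E alkenes, which are thermodynamically favoured but must be kept from light, hydrogenation catalysts and strong nucleophiles. Spermidine is unsymmetrical, so the ring A acyl group has to go to N8 (butylene end) and the ring B acyl group to N1 (propylene end), while the basic N5 stays unacylated and, later, unsulfated. The aryl hydrogensulfate does not survive acid, so it must come late and be followed only by neutral or basic, non-reducing operations. The two cinnamamides exclude catalytic hydrogenation at every stage. The ring must be closed without a template against the entropy of a 24-membered ring.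

The feature that opens a direct route is the 2-aryloxyphenol pattern of ring A, with the aryl ether at C3 next to the oxygen at C4. This is the pattern left when a para-substituted phenol is oxidised and trapped at an ortho carbon by a second phenol, so the ether bond and the macrocycle can be made in one event from two phenols.

## Retrosynthesis

**18 ⇒ 17 ⇒ 16.** The N5 carbamate and the O–S bond are cut last. The sulfate must follow all acidic and reductive chemistry, and N5 must then be freed without acid or hydrogen. That is why a fluoride-labile 2-(trimethylsilyl)ethyl carbamate sits on N5 from 13 onwards, rather than a tert-butyl or benzyl carbamate. Phenol 16 is neutral and has one phenol and no free amine, which is all the forward O-sulfation asks for.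

**16 ⇒ 15.** Three aryl C–H bonds are traced back to one C–Br on ring A (C5) and two C–Cl on ring B (C3', C5'). This is no simplification; it is the price of the next cut. The forward step must reduce aryl halides and leave two conjugated alkenes alone, which rules out H2 over a heterogeneous metal and points to homogeneous formate transfer.

**15 ⇒ 14 ⇒ 13.** The bond between the ring B oxygen and ring A C3 is cut. This opens the ether and the macrocycle at once and leaves the acyclic bis-phenol diamide 13, through dienone 14. The neighbouring cut at an amide bond would need the diaryl ether made earlier in a separate coupling, a protecting group on the ring A phenol, and two differentiated carboxyl groups as well as two differentiated amines. The forward step must couple oxygen to carbon in one direction only, intramolecularly, and without touching the alkenes.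

**13 ⇒ 12 ⇒ 11.** The carbamate C–N bond is cut, then a methylene bridge between N1 and N5 is added back. In 11 the nitrogen N5 is tertiary and part of an aminal, so it cannot be acylated; the bridge is what differentiates the three nitrogens. The forward steps are excision of the bridge and carbamoylation of the one secondary amine of 12.

**11 ⇒ 9 + 5 and 9 ⇒ 7 + 3.** The two amide bonds are cut. The primary amine of 7 is acylated first with acid 3 (through active ester 8), then the less reactive aminal N–H of 9 with acid 5 (through active ester 10). The phenols stay free, because esters of such acidic phenols would themselves act as acyl donors. The forward acylations must distinguish a primary amine from an aminal N–H.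

**7 ⇒ 6.** The aminal is opened to spermidine 6. Only the 1,3-diamine half can form a six-membered ring with a one-carbon unit, so N8 is left as the only primary amine.

**3 ⇒ 1 + 2 and 5 ⇒ 4 + 2.** Each alkene is cut to a commercial dihalo-hydroxybenzaldehyde (1 or 4) and malonic acid 2. Decarboxylative condensation gives the E acids directly.

## Roads not taken

**Alternative 1:** The cut runs through two C–C bonds of ring B. Methyl coumalate A2 and the aryl ethynyl ether A3 would combine in an inverse-electron-demand Diels–Alder reaction with loss of CO2, giving benzoate A1 with the ether oxygen already para to the ester.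
- Merits: regiochemistry follows from the polarity of the two partners; no halogen is introduced or removed; no oxidation is run beside the alkenes. The uncertain step sits early, on cheap material. The ester and the acetal of A1 are already differentiated, which helps the N1/N8 assignment.
- Weak points: A3 needs a multi-step preparation with strong base and is not a storable reagent. A1 holds ring B carbon at the ester level, so reduction, reoxidation and two separate olefinations follow. Both amide bonds remain, one of them as a macrolactamisation. The 4-methoxybenzyl ether must later be removed beside a carbamate.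
- Comparison: Alternative 1 is better in where its risk falls and in needing no dehalogenation. The chosen plan sets against this about half the step count, commercial arenes, and a ring closure that is the ether formation itself.

**Alternative 2:** The cut runs through two C–C bonds of ring A. Methyl coumalate A2 and the bis-silyl ketene acetal A5 would undergo Diels–Alder addition, loss of CO2 and elimination of trimethylsilanol to give A4.
- Merits: ring A emerges with the free C4 hydroxyl and the C3 aryloxy group correctly differentiated. The ring B bromide is a handle for a Heck reaction with an N-acryloyl polyamine, which would install the ring B cinnamamide convergently.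
- Weak points: A5 is a moisture-sensitive reagent, and cycloaddition with aromatisation of an α-aryloxy ketene acetal is less secure than the phenol oxidation used here. The ring A ester needs reduction, reoxidation and olefination with the phenol protected. The macrocycle must still be closed by lactamisation.
- Comparison: Alternative 2 has the better end game, with no aryl halide to remove beside the alkenes. The chosen plan has fewer steps, no phenol protecting groups, and both amides made intermolecularly.

**Alternative 3:** The cut lies in the polyamine, at C3–C4 and C4–N5 of the butylene chain. The N-allyl amide A7, which carries the terminal primary amine, would undergo linear hydroformylation and intramolecular reductive amination under CO/H2 with Rh(acac)(CO)2 and Xantphos, giving A6 with N5 free.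
- Merits: it is atom-economical, builds the triamine without ever differentiating the nitrogens of spermidine, and needs no N5 protecting group up to ring closure. In this respect it is better than the chosen plan.
- Weak points: a rhodium hydride under H2 can hydrogenate or hydroformylate the two cinnamamides. N-allyl amides tend to give branched aldehydes or isomerise to enamides. The new secondary amine can react a second time. Imine formation across a 24-membered ring competes with oligomers. The diaryl ether must be made beforehand, and N5 must still be protected before sulfation.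
- Comparison: both plans carry a chemoselectivity question at the alkenes, here in step 9, there in the ring closure. The chosen plan sets against the protecting-group economy of Alternative 3 a single step that makes the ether and closes the ring.

Key step: step 8

Remark on the chemistry: 18 is assumed to be isolated as its inner salt (N5 ammonium, aryl sulfate anion), the form in which the neutral formula exists; 17 is handled as the sodium salt.

## Steps

Step 1
Reactants: 1 3,5-dibromo-4-hydroxybenzaldehyde; 2 malonic acid
Product: 3 (E)-3-(3,5-dibromo-4-hydroxyphenyl)prop-2-enoic acid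
Conditions: pyridine, piperidine (cat.), 80 °C; then aq HCl
Reagents that add atoms: malonic acid (2), OC(=O)CC(=O)O
Why: Knoevenagel–Doebner condensation; decarboxylative elimination of the arylidenemalonic acid gives the E acid as the thermodynamic isomer.

Step 2
Reactants: 4 3,5-dichloro-4-hydroxybenzaldehyde; 2 malonic acid
Product: 5 (E)-3-(3,5-dichloro-4-hydroxyphenyl)prop-2-enoic acid
Conditions: pyridine, piperidine (cat.), 80 °C; then aq HCl
Reagents that add atoms: malonic acid (2), OC(=O)CC(=O)O
Why: Knoevenagel–Doebner condensation as in step 1; the E alkene is set by the decarboxylative elimination.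

Step 3
Reactants: 6 spermidine
Product: 7 4-(hexahydropyrimidin-1-yl)butan-1-amine
Conditions: 37% aq HCHO (1.0 equiv), H2O, 0 °C→rt
Reagents that add atoms: formaldehyde, C=O
Why: Aminal formation; only the 1,3-diamine part of spermidine can close a six-membered ring, so N1 and N5 are bridged and N8 remains the only primary amine.

Step 4
Reactants: 3 (E)-3-(3,5-dibromo-4-hydroxyphenyl)prop-2-enoic acid; 7 4-(hexahydropyrimidin-1-yl)butan-1-amine
Product: 9 (E)-3-(3,5-dibromo-4-hydroxyphenyl)-N-[4-(hexahydropyrimidin-1-yl)butyl]prop-2-enamide, via succinimidyl ester 8 (not isolated)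
Conditions: N-hydroxysuccinimide, DCC, THF, 0 °C→rt, filter; then 7 (1.0 equiv), i-Pr2NEt, THF–DMF, −20→0 °C
Reagents that add atoms: N-hydroxysuccinimide, O=C1CCC(=O)N1O (its atoms stay in intermediate 8 only)
Why: Active-ester amide formation; the mild succinimidyl ester is taken up by the unhindered primary amine faster than by the less basic aminal N–H, and the ionised dihalophenol is too poor a nucleophile to compete.

Step 5
Reactants: 9 (E)-3-(3,5-dibromo-4-hydroxyphenyl)-N-[4-(hexahydropyrimidin-1-yl)butyl]prop-2-enamide; 5 (E)-3-(3,5-dichloro-4-hydroxyphenyl)prop-2-enoic acid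
Product: 11 (E)-3-(3,5-dibromo-4-hydroxyphenyl)-N-{4-[3-((E)-3-(3,5-dichloro-4-hydroxyphenyl)prop-2-enoyl)hexahydropyrimidin-1-yl]butyl}prop-2-enamide, via succinimidyl ester 10 (not isolated)
Conditions: N-hydroxysuccinimide, DCC, THF, 0 °C→rt, filter; then 9, i-Pr2NEt, DMF, rt→40 °C; then K2CO3, MeOH, rt
Reagents that add atoms: N-hydroxysuccinimide, O=C1CCC(=O)N1O (its atoms stay in intermediate 10 only)
Why: Active-ester acylation of the only remaining N–H amine (the cyclic aminal nitrogen, N1 of spermidine); the tertiary N5 cannot react, and the brief methanolysis returns any phenol ester formed by over-acylation.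

Step 6
Reactants: 11 (E)-3-(3,5-dibromo-4-hydroxyphenyl)-N-{4-[3-((E)-3-(3,5-dichloro-4-hydroxyphenyl)prop-2-enoyl)hexahydropyrimidin-1-yl]butyl}prop-2-enamide
Product: 12 N8-[(E)-3,5-dibromo-4-hydroxycinnamoyl]-N1-[(E)-3,5-dichloro-4-hydroxycinnamoyl]spermidine
Conditions: malonic acid, pyridine, EtOH, reflux
Reagents that add atoms: none
Why: Knoevenagel-type excision of the aminal methylene; the N-acyl aminal opens to an iminium ion that hands its one-carbon unit to malonic acid, leaving the N1 amide N–H and the free secondary N5.

Step 7
Reactants: 12 N8-[(E)-3,5-dibromo-4-hydroxycinnamoyl]-N1-[(E)-3,5-dichloro-4-hydroxycinnamoyl]spermidine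
Product: 13 N8-[(E)-3,5-dibromo-4-hydroxycinnamoyl]-N1-[(E)-3,5-dichloro-4-hydroxycinnamoyl]-N5-[2-(trimethylsilyl)ethoxycarbonyl]spermidine
Conditions: Teoc-OSu, Et3N, DMF, rt
Reagents that add atoms: N-[2-(trimethylsilyl)ethoxycarbonyloxy]succinimide (Teoc-OSu), C[Si](C)(C)CCOC(=O)ON1C(=O)CCC1=O
Why: Carbamate formation at the only basic amine; the hindered, acidic dihalophenols and the amide N–H groups do not compete, and any aryl carbonate is lost on aqueous work-up.

Step 8
Reactants: 13 N8-[(E)-3,5-dibromo-4-hydroxycinnamoyl]-N1-[(E)-3,5-dichloro-4-hydroxycinnamoyl]-N5-[2-(trimethylsilyl)ethoxycarbonyl]spermidine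
Product: 15 N5-Teoc macrocyclic diaryl ether (ring B oxygen on ring A C3; ring A 5-bromo-4-hydroxy; ring B 3',5'-dichloro), via aryloxybromodienone 14 (not isolated)
Conditions: undivided cell, glassy-carbon anode, Pt cathode, LiClO4, MeOH, constant current (about 2 F/mol), about 1 mM, rt; then Zn dust, AcOH, rt
Reagents that add atoms: none
Why: Anodic two-electron oxidation of the more easily oxidised ring A 2,6-dibromophenol gives a phenoxonium-type species whose ortho carbon C3 is captured by the oxygen of the ring B 2,6-dichlorophenol, giving the 6-aryloxy-6-bromocyclohexa-2,4-dienone 14; zinc in acetic acid then cleaves the C–Br bond at the sp3 carbon and the arene is restored as 15. The closest known reaction type is the anodic (or Tl(NO3)3-mediated) oxidation of o,o'-dihalophenols followed by zinc reduction to 2-aryloxyphenols, which has also served for ring closure of bis-phenol amides. The 24-membered ring is closed in the C–O bond-forming event itself, by intramolecular attack of the ring B oxygen on C3 of oxidised ring A at high dilution. No stereocentre remains in 15: the sp3 carbon of 14 is transient and is flattened by the reduction, and the E alkenes are not touched. The direction of coupling is secured by the bromine-for-chlorine difference between the rings. Carbon–carbon coupling is blocked by halogens at every ortho position and by the side chains at both para positions, and the alkenes are deactivated towards oxidation by their amide carbonyls. Methanol adducts of oxidised ring A are returned to 13 by the zinc and can be resubmitted, and the carbamate and amides oxidise only well above the potential needed.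

Step 9
Reactants: 15 N5-Teoc macrocyclic diaryl ether (ring A 5-bromo-4-hydroxy; ring B 3',5'-dichloro)
Product: 16 N5-Teoc macrocyclic diaryl ether with free ring A phenol and no halogen
Conditions: Pd(OAc)2 (cat.), XPhos (cat.), HCO2Na (excess), DMF–H2O, 90 °C
Reagents that add atoms: none
Why: Palladium-catalysed formate hydrodehalogenation: zerovalent palladium inserts into each C–Br and C–Cl bond, formate replaces halide, CO2 is lost and C–H reductive elimination follows. The aryl palladium hydride should collapse faster than it can add to the 1,2-disubstituted, amide-deactivated alkenes, and neither H2 nor a metal surface is present.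

Step 10
Reactants: 16 N5-Teoc macrocyclic diaryl ether with free ring A phenol and no halogen
Product: 17 sodium salt of the N5-Teoc macrocyclic aryl sulfate
Conditions: SO3·pyridine, pyridine, rt→40 °C; then aq NaHCO3
Reagents that add atoms: sulfur trioxide–pyridine complex, [O-]S(=O)(=O)[n+]1ccccc1; sodium hydrogencarbonate, [Na+].OC(=O)[O-]
Why: O-sulfation of the single phenol with the SO3·pyridine complex; the secondary amides and the carbamate do not react at this temperature and N5 is masked, so no sulfamate can form.

Step 11
Reactants: 17 sodium salt of the N5-Teoc macrocyclic aryl sulfate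
Product: 18 target macrocycle (inner salt of the N5 ammonium and the ring A C4 aryl sulfate)
Conditions: Bu4NF, THF, rt→40 °C; then aq AcOH; reversed-phase chromatography (C18, MeCN–H2O)
Reagents that add atoms: none
Why: Fluoride-induced fragmentation of the 2-(trimethylsilyl)ethyl carbamate: attack at silicon releases ethene and the carbamate anion, which loses CO2. The conditions are neither acidic nor reducing, so the aryl sulfate and both E alkenes persist.

## Compound list

1 | 3,5-dibromo-4-hydroxybenzaldehyde | O=Cc1cc(Br)c(O)c(Br)c1 | starting material
2 | malonic acid | OC(=O)CC(=O)O | starting material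
3 | (E)-3-(3,5-dibromo-4-hydroxyphenyl)prop-2-enoic acid | OC(=O)/C=C/c1cc(Br)c(O)c(Br)c1 | intermediate
4 | 3,5-dichloro-4-hydroxybenzaldehyde | O=Cc1cc(Cl)c(O)c(Cl)c1 | starting material
5 | (E)-3-(3,5-dichloro-4-hydroxyphenyl)prop-2-enoic acid | OC(=O)/C=C/c1cc(Cl)c(O)c(Cl)c1 | intermediate
6 | spermidine (N1-(3-aminopropyl)butane-1,4-diamine) | NCCCNCCCCN | starting material
7 | 4-(hexahydropyrimidin-1-yl)butan-1-amine | NCCCCN1CCCNC1 | intermediate
8 | N-succinimidyl (E)-3-(3,5-dibromo-4-hydroxyphenyl)prop-2-enoate | O=C(/C=C/c1cc(Br)c(O)c(Br)c1)ON1C(=O)CCC1=O | intermediate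
9 | (E)-3-(3,5-dibromo-4-hydroxyphenyl)-N-[4-(hexahydropyrimidin-1-yl)butyl]prop-2-enamide | O=C(/C=C/c1cc(Br)c(O)c(Br)c1)NCCCCN1CCCNC1 | intermediate
10 | N-succinimidyl (E)-3-(3,5-dichloro-4-hydroxyphenyl)prop-2-enoate | O=C(/C=C/c1cc(Cl)c(O)c(Cl)c1)ON1C(=O)CCC1=O | intermediate
11 | (E)-3-(3,5-dibromo-4-hydroxyphenyl)-N-{4-[3-((E)-3-(3,5-dichloro-4-hydroxyphenyl)prop-2-enoyl)hexahydropyrimidin-1-yl]butyl}prop-2-enamide | O=C(/C=C/c1cc(Br)c(O)c(Br)c1)NCCCCN1CCCN(C1)C(=O)/C=C/c1cc(Cl)c(O)c(Cl)c1 | intermediate
12 | N8-[(E)-3,5-dibromo-4-hydroxycinnamoyl]-N1-[(E)-3,5-dichloro-4-hydroxycinnamoyl]spermidine | O=C(/C=C/c1cc(Br)c(O)c(Br)c1)NCCCCNCCCNC(=O)/C=C/c1cc(Cl)c(O)c(Cl)c1 | intermediate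
13 | N8-[(E)-3,5-dibromo-4-hydroxycinnamoyl]-N1-[(E)-3,5-dichloro-4-hydroxycinnamoyl]-N5-[2-(trimethylsilyl)ethoxycarbonyl]spermidine | O=C(/C=C/c1cc(Br)c(O)c(Br)c1)NCCCCN(C(=O)OCC[Si](C)(C)C)CCCNC(=O)/C=C/c1cc(Cl)c(O)c(Cl)c1 | intermediate
14 | macrocyclic 6-aryloxy-6-bromocyclohexa-2,4-dienone (ring A in dienone form, C3 sp3 with Br and the ring B oxygen, racemic at that carbon; N5-Teoc) | O=C1/C=C/C2=CC(Br)(Oc3c(Cl)cc(cc3Cl)/C=C/C(=O)NCCCN(C(=O)OCC[Si](C)(C)C)CCCCN1)C(=O)C(Br)=C2 | intermediate
15 | N5-Teoc macrocyclic diaryl ether, ring A 3-aryloxy-5-bromo-4-hydroxy, ring B 3',5'-dichloro, both alkenes E | O=C1/C=C/c2cc(Br)c(O)c(c2)Oc2c(Cl)cc(cc2Cl)/C=C/C(=O)NCCCN(C(=O)OCC[Si](C)(C)C)CCCCN1 | intermediate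
16 | N5-Teoc macrocyclic diaryl ether with free ring A C4 phenol and no halogen, both alkenes E | O=C1/C=C/c2ccc(O)c(c2)Oc2ccc(cc2)/C=C/C(=O)NCCCN(C(=O)OCC[Si](C)(C)C)CCCCN1 | intermediate
17 | sodium salt of the N5-Teoc macrocyclic ring A C4 aryl sulfate, both alkenes E | O=C1/C=C/c2ccc(OS(=O)(=O)[O-])c(c2)Oc2ccc(cc2)/C=C/C(=O)NCCCN(C(=O)OCC[Si](C)(C)C)CCCCN1.[Na+] | intermediate
18 | CID124202369, 24-membered N1,N8-bis[(E)-cinnamoyl]spermidine diaryl ether with ring A C4 hydrogensulfate | O=C1/C=C/c2ccc(OS(=O)(=O)O)c(c2)Oc2ccc(cc2)/C=C/C(=O)NCCCNCCCCN1 | target

## Step count and least certain steps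

Total steps: 11. Longest linear sequence: 9 steps (6 → 18 through steps 3–11; equally 1 → 18 through steps 1 and 4–11).

**Step 8 (key step).** What may go wrong:
- capture of oxidised ring A by methanol instead of by the distant ring B oxygen;
- intermolecular coupling to dimers and oligomers;
- radical coupling through the carbon next to the carbonyl of the ring A cinnamoyl unit;
- coupling in the reverse direction if the two phenols are oxidised at similar potentials.

The first is partly self-correcting, since zinc returns 13; the others lose material.

Fallback (sets out from 7, returns at 16): the ether bond is made by copper-mediated O-arylation instead of phenol oxidation.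
- Commercial 3-bromo-4-hydroxybenzaldehyde is O-allylated (allyl bromide, K2CO3, DMF) to 4-(allyloxy)-3-bromobenzaldehyde F1.
- Doebner condensation of F1 with 2 gives (E)-3-[4-(allyloxy)-3-bromophenyl]prop-2-enoic acid F2.
- F2 is coupled to the primary amine of 7 (EDC·HCl, HOBt) to give the N8 amide F3.
- The aminal nitrogen of F3 is acylated with commercial (E)-4-hydroxycinnamic acid (EDC·HCl, HOBt) to give the bis-amide aminal F4.
- The methylene bridge is excised as in step 6 to give the N5-free diamide F5, and Teoc-OSu gives the N5-Teoc bromide–phenol F6.
- Intramolecular Ullmann ether synthesis (CuI, N,N-dimethylglycine, Cs2CO3, dioxane, 90 °C, high dilution) joins the ring B oxygen to ring A C3 and closes the same 24-membered ring, giving the O-allyl macrocycle F7.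
- Pd(PPh3)4 with morpholine removes the allyl group and delivers 16.

This fallback also bypasses step 9, at the cost of four extra operations.

**Step 9.** What may go wrong: conjugate reduction of one or both cinnamamides by palladium hydride, reductive Heck-type addition of an aryl palladium species to an alkene, or incomplete removal of the two chlorides flanking the ether oxygen.

Fallback (sets out from 15, returns at 16): the three carbon–halogen bonds are exchanged for carbon–boron bonds and then protonated, so that no metal hydride is generated. Miyaura borylation of 15 (Pd2(dba)3, XPhos, B2pin2, KOAc, dioxane, 100 °C) gives the tris(pinacolboronate) F8. Its boryl groups, each ortho to an oxygen substituent, are removed by base-promoted protodeboronation (aq K3PO4, dioxane, 90 °C) to give 16. Direct protodehalogenation during the borylation leads to the same product.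

**Step 4.** What may go wrong: loss of chemoselectivity, with acylation of the aminal N–H as well as N8, or sluggish acylation because the acidic phenol ties up the amine as a salt.

Fallback (sets out from 7, returns at 11): the two amines are told apart by a protecting group instead of by rate.
- Ethyl trifluoroacetate (MeCN, 0 °C) acylates only the primary amine of 7 and gives the N8-trifluoroacetamide F9.
- The aminal nitrogen, now the only free N–H amine, is acylated with succinimidyl ester 10 to give F10.
- K2CO3 in aqueous MeOH removes the trifluoroacetyl group to give the N8 amine F11.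
- Acylation of F11 with succinimidyl ester 8 gives 11.

## Further compounds

F1 | step 8 | 4-(allyloxy)-3-bromobenzaldehyde | O=Cc1ccc(OCC=C)c(Br)c1
F2 | step 8 | (E)-3-[4-(allyloxy)-3-bromophenyl]prop-2-enoic acid | OC(=O)/C=C/c1ccc(OCC=C)c(Br)c1
F3 | step 8 | (E)-3-[4-(allyloxy)-3-bromophenyl]-N-[4-(hexahydropyrimidin-1-yl)butyl]prop-2-enamide | O=C(/C=C/c1ccc(OCC=C)c(Br)c1)NCCCCN1CCCNC1
F4 | step 8 | (E)-3-[4-(allyloxy)-3-bromophenyl]-N-{4-[3-((E)-3-(4-hydroxyphenyl)prop-2-enoyl)hexahydropyrimidin-1-yl]butyl}prop-2-enamide | O=C(/C=C/c1ccc(OCC=C)c(Br)c1)NCCCCN1CCCN(C1)C(=O)/C=C/c1ccc(O)cc1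
F5 | step 8 | N8-[(E)-4-(allyloxy)-3-bromocinnamoyl]-N1-[(E)-4-hydroxycinnamoyl]spermidine | O=C(/C=C/c1ccc(OCC=C)c(Br)c1)NCCCCNCCCNC(=O)/C=C/c1ccc(O)cc1
F6 | step 8 | N8-[(E)-4-(allyloxy)-3-bromocinnamoyl]-N1-[(E)-4-hydroxycinnamoyl]-N5-[2-(trimethylsilyl)ethoxycarbonyl]spermidine | O=C(/C=C/c1ccc(OCC=C)c(Br)c1)NCCCCN(C(=O)OCC[Si](C)(C)C)CCCNC(=O)/C=C/c1ccc(O)cc1
F7 | step 8 | N5-Teoc macrocyclic diaryl ether with ring A C4 allyl ether, both alkenes E | O=C1/C=C/c2ccc(OCC=C)c(c2)Oc2ccc(cc2)/C=C/C(=O)NCCCN(C(=O)OCC[Si](C)(C)C)CCCCN1
F8 | step 9 | N5-Teoc macrocyclic diaryl ether with pinacolboryl groups at ring A C5 and ring B C3' and C5', both alkenes E | O=C1/C=C/c2cc(B3OC(C)(C)C(C)(C)O3)c(O)c(c2)Oc2c(B3OC(C)(C)C(C)(C)O3)cc(cc2B4OC(C)(C)C(C)(C)O4)/C=C/C(=O)NCCCN(C(=O)OCC[Si](C)(C)C)CCCCN1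
F9 | step 4 | 2,2,2-trifluoro-N-[4-(hexahydropyrimidin-1-yl)butyl]acetamide | O=C(NCCCCN1CCCNC1)C(F)(F)F
F10 | step 4 | N-{4-[3-((E)-3-(3,5-dichloro-4-hydroxyphenyl)prop-2-enoyl)hexahydropyrimidin-1-yl]butyl}-2,2,2-trifluoroacetamide | O=C(NCCCCN1CCCN(C1)C(=O)/C=C/c1cc(Cl)c(O)c(Cl)c1)C(F)(F)F
F11 | step 4 | (E)-1-[3-(4-aminobutyl)hexahydropyrimidin-1-yl]-3-(3,5-dichloro-4-hydroxyphenyl)prop-2-en-1-one | NCCCCN1CCCN(C1)C(=O)/C=C/c1cc(Cl)c(O)c(Cl)c1
A1 | alternative 1 | methyl 4-[5-(1,3-dioxolan-2-yl)-2-(4-methoxybenzyloxy)phenoxy]benzoate | COC(=O)c1ccc(Oc2cc(C3OCCO3)ccc2OCc2ccc(OC)cc2)cc1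
A2 | alternative 1 | methyl coumalate (methyl 2-oxo-2H-pyran-5-carboxylate) | COC(=O)C1=COC(=O)C=C1
A3 | alternative 1 | 2-[3-(ethynyloxy)-4-(4-methoxybenzyloxy)phenyl]-1,3-dioxolane | C#COc1cc(C2OCCO2)ccc1OCc1ccc(OC)cc1
A4 | alternative 2 | methyl 3-(4-bromophenoxy)-4-hydroxybenzoate | COC(=O)c1ccc(O)c(Oc2ccc(Br)cc2)c1
A5 | alternative 2 | bis(trimethylsilyl) ketene acetal of (4-bromophenoxy)acetic acid | C[Si](C)(C)OC(O[Si](C)(C)C)=COc1ccc(Br)cc1
A6 | alternative 3 | 4-methoxybenzyl-protected macrocycle with free N5, both alkenes E | O=C1/C=C/c2ccc(OCc3ccc(OC)cc3)c(c2)Oc2ccc(cc2)/C=C/C(=O)NCCCNCCCCN1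
A7 | alternative 3 | (E)-N-allyl-3-{3-[4-((E)-3-(3-aminopropylamino)-3-oxoprop-1-enyl)phenoxy]-4-(4-methoxybenzyloxy)phenyl}prop-2-enamide | C=CCNC(=O)/C=C/c1ccc(OCc2ccc(OC)cc2)c(Oc2ccc(/C=C/C(=O)NCCCN)cc2)c1
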